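(The numbers in the tables stem from a simulated flask with constants of no real substance; the scatter is artificial.)

In a closed flask the reagent charged stays constant as a sum: reagent left, twice the self-condensation product, and the target with what is made from it. In this flask the reagent is the limiting reagent, 0.0450 M against 0.050 M of solid substrate, so I turned the question round: for the target to hold the reagent charged, with none of it left or self-condensed, the target would have to stand at 90.0 % of the solid substrate.

| flask | solid substrate | reagent | remark | time |
|---|---|---|---|---|
| beta | 0.050 M | 0.030 M | run made earlier |  |
| theta | 0.050 M | 0.068 M | run made earlier |  |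
| zeta | 0.075 M | 0.045 M | run made earlier |  |
| flask | 0.050 M | 0.0450 M |  | 6.0 min |

| run | time / min | target / % | dissolved substrate / % |
|---|---|---|---|
| beta | 1.50 | 0.8 | 12.6 |
| beta | 3.00 | 0.3 | 21.3 |
| beta | 5.00 | 2.6 | 30.3 |
| beta | 6.00 | 3.1 | 32.0 |
| theta | 0.833 | 0.7 | 8.2 |
| theta | 2.00 | 1.7 | 15.6 |
| theta | 4.00 | 2.9 | 25.4 |
| theta | 6.00 | 3.6 | 31.2 |
| zeta | 0.500 | 0 | 3.7 |
| zeta | 1.00 | 0 | 6.5 |
| zeta | 2.50 | 0.4 | 12.5 |
| zeta | 6.00 | 2.7 | 22.2 |

(readings scatter by 0.5 percentage points)

* the target standing at 6.0 min, as a percentage of the solid substrate charged
* concentration of dissolved substrate in solution at 6.0 min, in percent of saturation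

- a species is counted by the solid substrate in it: one side product counts as two
- given per volume of solution although it is solid: solid substrate
- steps that have been proposed: solid substrate <-> dissolved substrate; dissolved substrate + reagent -> target; dissolved substrate + target -> side product; 2 reagent -> self-condensation product; target <-> isomer of the product
- at the start none of the solid substrate is in solution
- dissolved substrate means what is dissolved; the solid is not counted in it

The earlier runs stood far from that. I multiplied each target reading at 6.00 min by its solid charge and got 1.55 mM in beta, 1.80 mM in theta and 2.03 mM in zeta, while the reagent charge ran from 0.030 M to 0.068 M. Their mean, 1.79 mM, is what I called the target level, the molar concentration of target at that time. It is 3.98 % of this flask's reagent charge, so my balance put nearly all of that charge in the other terms. Dividing the level by this flask's solid charge, I expected 3.58 %. The forecast, lower than mine, gave 3.4 % and 63 %: “yield responds sublinearly, probably because reagent self-condenses and target is lost”.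

The flask gave 3.21 % and 66.2 %.

    solid substrate ⇌ dissolved substrate, rate k1*(cs1 - [dissolved substrate]) while solid is left; crystals form when [dissolved substrate] > cs1 (solubility = 24.0 mM, k = 0.00360 s⁻¹)
    dissolved substrate + reagent → target (k = 0.0360 M⁻¹ s⁻¹)
    dissolved substrate + target → side product (k = 0.0420 M⁻¹ s⁻¹)
    2 reagent → self-condensation product (k = 0.0690 M⁻¹ s⁻¹)
    target ⇌ isomer of the product (K = 1.60, k = 0.00270 s⁻¹)

That yield is a target level of 1.61 mM, and in this flask the 0.0150 M of self-condensation product held 66.7 % of the reagent charged, with 28 % left. The neighbouring flask was charged with 0.020 M of solid substrate and the same reagent. Dividing this flask's level by that charge gave 8.03 %, and the neighbouring flask stood at 8.03 %, a target level of 1.61 mM, with 7.75 % still solid and 28 % of its reagent left.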